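Percent of the substrate charged per half hour is my unit, so that progress curves of different charge stand on one scale.

all flasks: gas phase 200 mM (held)
- violet: substrate 1.1 M; protic impurity 1.7 M; run made earlier
- ochre: substrate 2.5 M; protic impurity 1.7 M; run made earlier
- amber: substrate 1.7 M; protic impurity 0.85 M; run made earlier
- flask: substrate 1.7 M; protic impurity 1.70 M; time 1.0 h

- violet (time / min: target / %): 5.00: 1.8; 15.0: 7.0; 30.0: 14.0; 40.0: 16.2; 60.0: 19.6
- ochre (time / min: target / %): 5.00: 2.2; 15.0: 7.2; 30.0: 12.3; 40.0: 14.8; 60.0: 17.3
- amber (time / min: target / %): 5.00: 2.8; 15.0: 7.8; 30.0: 12.5; 40.0: 14.8; 60.0: 18.5

(readings scatter by 0.5 percentage points)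

- at the start none of the gas is dissolved
- reactions considered so far: dissolved gas + target -> over-reacted product; dissolved gas + protic impurity -> quenched reagent; gas phase <-> dissolved gas; dissolved gas -> decomposed reagent; substrate <-> dormant form; substrate + dissolved gas -> target

- north-east: doubling the transfer coefficient of the gas phase, all else as stated
- north-west: doubling the saturation concentration of gas phase, all else as stated

- how much target there is at 1.0 h, in percent of the substrate charged
- the change that raises the amount of target at 1.0 h, in percent of the substrate charged most ("none" if none brings more than 2 percentage points) (north-east / north-west / none)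
- amount of target at 1.0 h, in percent of the substrate charged, after north-east

I replace each curve by its mean rate in the two halves of the hour and divide the second by the first. Pooled over the runs this gives 0.428: the carry-on ratio ρ, the target made in the second half hour per unit made in the first. Singly, violet gives 0.400, ochre 0.407 and amber 0.480, and raising amber's half-hour reading by its scatter of 0.5 percentage points gives 0.423. So, within the scatter of the readings, one number serves for these 3 runs.

Violet and ochre share the flask's impurity and bracket its charge. Their mean half-hour reading, 13.2%, times one plus ρ gives me 18.8% for the flask at 1.0 h. One number does not serve across time, though: the same ratio from 15.0 min to 30.0 min is 0.764, larger than ρ, so in these readings the ratio falls with time.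

The forecast gives 18.5% (17.5% to 19.5%), names north-west, and puts north-east at 19.5%, holding that “transfer is not strongly limiting”.

The flask gives 18.4%; north-west gains 12 points and north-east 3.1 points, reaching 21.6%.

    dissolved gas + target → over-reacted product (k = 0.00240 M⁻¹ min⁻¹)
    dissolved gas + protic impurity → quenched reagent (k = 0.00130 M⁻¹ min⁻¹)
    gas phase ⇌ dissolved gas, rate k3*(csat - [dissolved gas]) (kL = 0.200 min⁻¹)
    dissolved gas → decomposed reagent (k = 0.00560 min⁻¹)
    substrate ⇌ dormant form (K = 7.20, k = 0.0550 min⁻¹)
    substrate + dissolved gas → target (k = 0.0830 M⁻¹ min⁻¹)

At 0.144 h the flask's substrate passes into dormant form, its resting state, 5.4 times as fast (forward rate alone) as into target. At 1.00 h the flask holds 72.0% of the charge as dormant form against 18.4% as target. Read at 0.517 h or 1.73 h, its target stands 5 points from that value. Left until 2.5 h, with each doubling of time multiplying the target by one plus ρ, the same flask should reach 29.5%; it gives 28.1%, lower, the direction in which the ratio was falling in the readings.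

The runs stem from a simulated flask with made-up constants; scatter was added.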